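**Strategy**

Everything rests on the C6–C7 single bond of the cross-conjugated dienone (prostanoid numbering: ester carbon C1, five-membered ring C8–C12). In one flask the C8 enolate of the complete bromo ring ketone (C8–C20) is formylated, the chelated formyl enolate is trapped as the (Z)-enol triflate at C7, and a Stille coupling with an (E)-alkenylstannane (C1–C6, carrying the C4 carbinol) forms C6–C7. The step exploits C7 as the exocyclic β-carbon of the C9 enone on the ring: chelation puts its leaving group cis to the C9 carbonyl, and retention delivers the (5E,7Z)-diene that a C7–C8 aldol condensation would leave to thermodynamics.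

Key step: step 12

Remark: compounds 1, 2, 10, 15 and 16 are taken as commercially available, and carbon nucleophiles are assumed to add to the carbonyl of a 4-silyloxycyclopent-2-enone anti to the silyloxy group.

**Route**

Step 1
Reactants: 1 (R)-4-[(tert-butyldimethylsilyl)oxy]cyclopent-2-en-1-one; 2 (1,3-dioxolan-2-ylmethyl)magnesium bromide
Product: 3 (1R,4R)-4-[(tert-butyldimethylsilyl)oxy]-1-(1,3-dioxolan-2-ylmethyl)cyclopent-2-en-1-ol
Conditions: CeCl3, THF, −78 → 0 °C; aq. NH4Cl
Reagents that add atoms: none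
Why: Cerium-modified Grignard 1,2-addition to the enone carbonyl should occur anti to the C4 silyloxy group (substrate control), which sets the future C12 carbinol centre with the hydroxyl cis to the silyl ether and brings in C13–C14 as a masked aldehyde.

Step 2
Reactants: 3 (1R,4R)-4-[(tert-butyldimethylsilyl)oxy]-1-(1,3-dioxolan-2-ylmethyl)cyclopent-2-en-1-ol
Product: 4 (1R,4R)-1-(1,3-dioxolan-2-ylmethyl)cyclopent-2-ene-1,4-diol
Conditions: Bu4NF, THF, 0 °C → rt
Reagents that add atoms: none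
Why: Fluoride-mediated desilylation should free the secondary allylic alcohol without touching the acetal or either stereocentre.

Step 3
Reactants: 4 (1R,4R)-1-(1,3-dioxolan-2-ylmethyl)cyclopent-2-ene-1,4-diol
Product: 5 (S)-4-(1,3-dioxolan-2-ylmethyl)-4-hydroxycyclopent-2-en-1-one
Conditions: MnO2, CH2Cl2, rt
Reagents that add atoms: none
Why: Manganese dioxide allylic oxidation should convert only the secondary allylic alcohol into the enone, the tertiary carbinol being inert, so that the carbonyl ends up at the future C9.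

Step 4
Reactants: 5 (S)-4-(1,3-dioxolan-2-ylmethyl)-4-hydroxycyclopent-2-en-1-one
Product: 6 (S)-2-bromo-4-(1,3-dioxolan-2-ylmethyl)-4-hydroxycyclopent-2-en-1-one
Conditions: Br2, CH2Cl2, 0 °C; then Et3N, 0 °C → rt
Reagents that add atoms: bromine BrBr
Why: Bromine addition to the enone followed by amine-induced dehydrobromination (α-bromination of an enone by addition–elimination) should place bromine at C10 at a stage where no other alkene is present.

Step 5
Reactants: 6 (S)-2-bromo-4-(1,3-dioxolan-2-ylmethyl)-4-hydroxycyclopent-2-en-1-one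
Product: 9 2-{(1S)-3-bromo-4-oxo-1-[(triethylsilyl)oxy]cyclopent-2-en-1-yl}acetaldehyde, via silyl ether acetal 7 (not isolated), via collidinium adduct 8 (not isolated)
Conditions: Et3SiOTf (excess), 2,4,6-collidine, CH2Cl2, −78 → 0 °C; then H2O, rt
Reagents that add atoms: triethylsilyl trifluoromethanesulfonate CC[Si](CC)(CC)OS(=O)(=O)C(F)(F)F; water O
Why: The silyl triflate should first silylate the tertiary alcohol and then open the dioxolane to a collidinium N,O-acetal that water hydrolyses to the aldehyde (silyl triflate/pyridine-base acetal cleavage), conditions under which the new silyl ether survives where aqueous acid would cleave it.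

Step 6
Reactants: 10 (Z)-hex-3-en-1-ol
Product: 11 (Z)-1-iodohex-3-ene
Conditions: I2, PPh3, imidazole, CH2Cl2, 0 °C → rt
Reagents that add atoms: iodine II
Why: Appel-type iodination of the primary alcohol should leave the Z alkene untouched.

Step 7
Reactants: 11 (Z)-1-iodohex-3-ene
Product: 12 [(Z)-hex-3-en-1-yl]triphenylphosphonium iodide
Conditions: PPh3, MeCN, reflux
Reagents that add atoms: triphenylphosphine c1ccc(cc1)P(c1ccccc1)c1ccccc1
Why: SN2 quaternisation of triphenylphosphine by the primary iodide should give the Wittig salt.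

Step 8
Reactants: 9 2-{(1S)-3-bromo-4-oxo-1-[(triethylsilyl)oxy]cyclopent-2-en-1-yl}acetaldehyde; 12 [(Z)-hex-3-en-1-yl]triphenylphosphonium iodide
Product: 14 (S)-2-bromo-4-[(2Z,5Z)-octa-2,5-dien-1-yl]-4-[(triethylsilyl)oxy]cyclopent-2-en-1-one, via phosphonium ylide 13 (not isolated)
Conditions: 12, NaN(SiMe3)2, THF, −78 °C; then 9, −78 → −20 °C
Reagents that add atoms: none
Why: Wittig olefination with the non-stabilised, lithium-free ylide is kinetically Z-selective and much faster at the aldehyde than at the hindered enone, so it should create the C14=C15 Z alkene of the skipped diene.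

Step 9
Reactants: 15 methyl 4-chloro-4-oxobutanoate; 16 (E)-1,2-bis(tributylstannyl)ethene
Product: 17 methyl (E)-4-oxo-6-(tributylstannyl)hex-5-enoate
Conditions: AlCl3, CH2Cl2, −78 → −20 °C
Reagents that add atoms: none
Why: Friedel–Crafts-type acyldestannylation of one C–Sn bond should give the (E)-β-stannyl enone with retention, the remaining stannyl group being deactivated by the new carbonyl.

Step 10
Reactants: 17 methyl (E)-4-oxo-6-(tributylstannyl)hex-5-enoate
Product: 18 methyl (4R,5E)-4-hydroxy-6-(tributylstannyl)hex-5-enoate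
Conditions: (S)-2-methyl-CBS-oxazaborolidine (cat.), catecholborane, toluene, −78 °C; then MeOH, aq. NaHCO3
Reagents that add atoms: none
Why: Corey–Bakshi–Shibata reduction, with the stannylvinyl group as the large substituent, should deliver hydride to the face that gives the (R)-allylic alcohol at C4 (catalyst control).

Step 11
Reactants: 18 methyl (4R,5E)-4-hydroxy-6-(tributylstannyl)hex-5-enoate
Product: 19 methyl (4R,5E)-4-[(triethylsilyl)oxy]-6-(tributylstannyl)hex-5-enoate
Conditions: Et3SiCl, imidazole, CH2Cl2, 0 °C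
Reagents that add atoms: chlorotriethylsilane CC[Si](Cl)(CC)CC
Why: Silyl ether protection should block the C4 hydroxyl so that the γ-hydroxy ester cannot lactonise before or during the coupling.

Step 12
Reactants: 14 (S)-2-bromo-4-[(2Z,5Z)-octa-2,5-dien-1-yl]-4-[(triethylsilyl)oxy]cyclopent-2-en-1-one; 19 methyl (4R,5E)-4-[(triethylsilyl)oxy]-6-(tributylstannyl)hex-5-enoate
Product: 22 methyl (4R,5E,7Z)-7-{(5R)-3-bromo-5-[(2Z,5Z)-octa-2,5-dien-1-yl]-2-oxo-5-[(triethylsilyl)oxy]cyclopent-3-en-1-ylidene}-4-[(triethylsilyl)oxy]hept-5-enoate, via lithium formyl enolate 20 (not isolated), via enol triflate 21 (not isolated)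
Conditions: LiN(SiMe3)2, THF, −78 °C; HCO2CH2CF3, −78 °C; N-(5-chloropyridin-2-yl)bis(trifluoromethanesulfonyl)imide, −78 → 0 °C; then 19, Pd2(dba)3, AsPh3, CuI, NMP, rt, dark; aq. NH4Cl
Reagents that add atoms: 2,2,2-trifluoroethyl formate O=COCC(F)(F)F
Why: Kinetic deprotonation at C8 and Claisen-type formylation should give the lithium chelate 20 of the C7-formyl ketone, whose U-shaped O–Li–O geometry is trapped on the C7 oxygen as the (Z)-enol triflate 21 with the triflate cis to the C9 carbonyl. Zerovalent palladium then inserts into the C7–O bond of this vinylogous acyl triflate, the alkenyl group of 19 is transferred from tin with copper assistance, and reductive elimination forms the C6–C7 bond. The closest known reaction types are chelation-controlled enol triflate formation from β-dicarbonyl enolates and the one-flask enol triflation/Stille coupling sequence. No ring is closed and no stereocentre is formed; the 5E geometry comes from 19 and the 7Z geometry from 21, both by retention, the latter supported by chelation of the C9 carbonyl oxygen to palladium in the alkenylpalladium intermediate. The step needs chemoselectivity for C7–OTf over C10–Br and for O-sulfonylation at the formyl-derived oxygen, which the vinylogous acyl activation of the triflate at room temperature and the lower hindrance of that oxygen should secure. Only C8 carries enolisable hydrogens, so the formylation is regiochemically unambiguous.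

Step 13
Reactants: 22 methyl (4R,5E,7Z)-7-{(5R)-3-bromo-5-[(2Z,5Z)-octa-2,5-dien-1-yl]-2-oxo-5-[(triethylsilyl)oxy]cyclopent-3-en-1-ylidene}-4-[(triethylsilyl)oxy]hept-5-enoate
Product: 23 methyl (4R,5E,7Z)-7-{(5R)-3-bromo-5-hydroxy-5-[(2Z,5Z)-octa-2,5-dien-1-yl]-2-oxocyclopent-3-en-1-ylidene}-4-hydroxyhept-5-enoate
Conditions: HF·pyridine, pyridine, THF, 0 °C → rt
Reagents that add atoms: none
Why: Pyridine-buffered fluoride desilylation should cleave both triethylsilyl ethers without base, so that the dienone, the skipped diene and the γ-hydroxy ester survive.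

**Compound list**

1 | (R)-4-[(tert-butyldimethylsilyl)oxy]cyclopent-2-en-1-one | O=C1C=C[C@H](O[Si](C)(C)C(C)(C)C)C1 | starting material
2 | (1,3-dioxolan-2-ylmethyl)magnesium bromide | Br[Mg]CC1OCCO1 | starting material
3 | (1R,4R)-4-[(tert-butyldimethylsilyl)oxy]-1-(1,3-dioxolan-2-ylmethyl)cyclopent-2-en-1-ol | O1CCOC1C[C@@]2(O)C=C[C@H](O[Si](C)(C)C(C)(C)C)C2 | intermediate
4 | (1R,4R)-1-(1,3-dioxolan-2-ylmethyl)cyclopent-2-ene-1,4-diol | O1CCOC1C[C@@]2(O)C=C[C@H](O)C2 | intermediate
5 | (S)-4-(1,3-dioxolan-2-ylmethyl)-4-hydroxycyclopent-2-en-1-one | O1CCOC1C[C@@]2(O)C=CC(=O)C2 | intermediate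
6 | (S)-2-bromo-4-(1,3-dioxolan-2-ylmethyl)-4-hydroxycyclopent-2-en-1-one | O1CCOC1C[C@@]2(O)C=C(Br)C(=O)C2 | intermediate
7 | (S)-2-bromo-4-(1,3-dioxolan-2-ylmethyl)-4-[(triethylsilyl)oxy]cyclopent-2-en-1-one | O1CCOC1C[C@@]2(O[Si](CC)(CC)CC)C=C(Br)C(=O)C2 | intermediate
8 | 1-[2-{(1S)-3-bromo-4-oxo-1-[(triethylsilyl)oxy]cyclopent-2-en-1-yl}-1-{2-[(triethylsilyl)oxy]ethoxy}ethyl]-2,4,6-trimethylpyridin-1-ium trifluoromethanesulfonate (both epimers at the N,O-acetal carbon) | CC[Si](CC)(CC)OCCOC(C[C@@]1(O[Si](CC)(CC)CC)C=C(Br)C(=O)C1)[n+]1c(C)cc(C)cc1C.[O-]S(=O)(=O)C(F)(F)F | intermediate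
9 | 2-{(1S)-3-bromo-4-oxo-1-[(triethylsilyl)oxy]cyclopent-2-en-1-yl}acetaldehyde | O=CC[C@@]1(O[Si](CC)(CC)CC)C=C(Br)C(=O)C1 | intermediate
10 | (Z)-hex-3-en-1-ol | CC/C=C\CCO | starting material
11 | (Z)-1-iodohex-3-ene | CC/C=C\CCI | intermediate
12 | [(Z)-hex-3-en-1-yl]triphenylphosphonium iodide | CC/C=C\CC[P+](c1ccccc1)(c1ccccc1)c1ccccc1.[I-] | intermediate
13 | [(Z)-hex-3-en-1-ylidene]triphenylphosphorane | CC/C=C\CC=P(c1ccccc1)(c1ccccc1)c1ccccc1 | intermediate
14 | (S)-2-bromo-4-[(2Z,5Z)-octa-2,5-dien-1-yl]-4-[(triethylsilyl)oxy]cyclopent-2-en-1-one | CC/C=C\C/C=C\C[C@@]1(O[Si](CC)(CC)CC)C=C(Br)C(=O)C1 | intermediate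
15 | methyl 4-chloro-4-oxobutanoate | COC(=O)CCC(=O)Cl | starting material
16 | (E)-1,2-bis(tributylstannyl)ethene | CCCC[Sn](CCCC)(CCCC)/C=C/[Sn](CCCC)(CCCC)CCCC | starting material
17 | methyl (E)-4-oxo-6-(tributylstannyl)hex-5-enoate | CCCC[Sn](CCCC)(CCCC)/C=C/C(=O)CCC(=O)OC | intermediate
18 | methyl (4R,5E)-4-hydroxy-6-(tributylstannyl)hex-5-enoate | CCCC[Sn](CCCC)(CCCC)/C=C/[C@H](O)CCC(=O)OC | intermediate
19 | methyl (4R,5E)-4-[(triethylsilyl)oxy]-6-(tributylstannyl)hex-5-enoate | CCCC[Sn](CCCC)(CCCC)/C=C/[C@H](O[Si](CC)(CC)CC)CCC(=O)OC | intermediate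
20 | lithium (Z)-{(5R)-3-bromo-5-[(2Z,5Z)-octa-2,5-dien-1-yl]-2-oxo-5-[(triethylsilyl)oxy]cyclopent-3-en-1-ylidene}methanolate | CC/C=C\C/C=C\C[C@@]1(O[Si](CC)(CC)CC)C=C(Br)C(=O)/C1=C\[O-].[Li+] | intermediate
21 | (Z)-{(5R)-3-bromo-5-[(2Z,5Z)-octa-2,5-dien-1-yl]-2-oxo-5-[(triethylsilyl)oxy]cyclopent-3-en-1-ylidene}methyl trifluoromethanesulfonate | CC/C=C\C/C=C\C[C@@]1(O[Si](CC)(CC)CC)C=C(Br)C(=O)/C1=C\OS(=O)(=O)C(F)(F)F | intermediate
22 | methyl (4R,5E,7Z)-7-{(5R)-3-bromo-5-[(2Z,5Z)-octa-2,5-dien-1-yl]-2-oxo-5-[(triethylsilyl)oxy]cyclopent-3-en-1-ylidene}-4-[(triethylsilyl)oxy]hept-5-enoate | CC/C=C\C/C=C\C[C@@]1(O[Si](CC)(CC)CC)C=C(Br)C(=O)/C1=C\C=C\[C@H](O[Si](CC)(CC)CC)CCC(=O)OC | intermediate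
23 | methyl (4R,5E,7Z)-7-{(5R)-3-bromo-5-hydroxy-5-[(2Z,5Z)-octa-2,5-dien-1-yl]-2-oxocyclopent-3-en-1-ylidene}-4-hydroxyhept-5-enoate | CC/C=C\C/C=C\C[C@@]1(O)C=C(Br)C(=O)/C1=C\C=C\[C@H](O)CCC(=O)OC | target

**Step count and risks**

Total steps: 13. Longest linear sequence: 8 steps (steps 1, 2, 3, 4, 5, 8, 12, 13).

Steps most likely to fail:

1. Step 12. The enolate may lose the C12 silanolate by β-elimination or self-condense, the Z geometry may erode during O-sulfonylation, zerovalent palladium may insert into the C10–Br bond, or carried-over lithium and triflamide salts may stall the catalyst. The fallback separates the stages and removes palladium. It sets out from 14: the formylation and triflation are run alone and triflate 21 is isolated by fast chromatography on buffered silica. A vinylogous Finkelstein exchange (NaI, acetone, 0 °C, dark) should give (4R,5Z)-2-bromo-5-(iodomethylidene)-4-[(2Z,5Z)-octa-2,5-dien-1-yl]-4-[(triethylsilyl)oxy]cyclopent-2-en-1-one F1. This iodide and stannane 19 are then joined by stoichiometric copper thiophene-2-carboxylate (monovalent copper) in NMP at 0 °C, a palladium-free Stille-type coupling through an alkenylcopper species that favours β-iodo enones with the iodide cis to the carbonyl and should leave the C–Br bond alone. The fallback comes back to the route at 22.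

2. Step 8. The basic ylide may deprotonate C8, add to the α-bromo enone, or expel the β-silyloxy group from the aldehyde. The fallback moves the olefination to a stage without an enone and the bromination to a nucleophilic manifold. It sets out from 3.
   - Et3SiOTf and 2,4,6-collidine, then water (as in step 5), should give 2-{(1R,4R)-4-[(tert-butyldimethylsilyl)oxy]-1-[(triethylsilyl)oxy]cyclopent-2-en-1-yl}acetaldehyde F2.
   - Wittig olefination with ylide 13 should give (1S,4R)-4-[(tert-butyldimethylsilyl)oxy]-1-[(2Z,5Z)-octa-2,5-dien-1-yl]-1-[(triethylsilyl)oxy]cyclopent-2-ene F3.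
   - Bu4NF removes both silyl groups to give (1S,4R)-1-[(2Z,5Z)-octa-2,5-dien-1-yl]cyclopent-2-ene-1,4-diol F4.
   - MnO2 gives (S)-4-hydroxy-4-[(2Z,5Z)-octa-2,5-dien-1-yl]cyclopent-2-en-1-one F5.
   - Because bromine cannot be used beside the skipped diene, nucleophilic epoxidation of the enone (H2O2, NaOH, MeOH, 0 °C) gives (4S)-4-hydroxy-4-[(2Z,5Z)-octa-2,5-dien-1-yl]-6-oxabicyclo[3.1.0]hexan-2-one F6.
   - Bromide opening at the α-carbon with dehydration (aq. HBr, acetone, 0 °C) gives (S)-2-bromo-4-hydroxy-4-[(2Z,5Z)-octa-2,5-dien-1-yl]cyclopent-2-en-1-one F7.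
   - Silylation (Et3SiOTf, 2,6-lutidine, −78 °C) comes back to the route at 14.

3. Step 5. Excess silyl triflate may enolise the C9 ketone to a silyl dienol ether, the pyridinium adduct may form incompletely, or the tertiary silyl ether may be lost on hydrolysis. The fallback replaces the acetal by an allyl group that is unveiled oxidatively. It sets out from 1.
   - Allylmagnesium bromide with CeCl3 should give (1S,4R)-4-[(tert-butyldimethylsilyl)oxy]-1-(prop-2-en-1-yl)cyclopent-2-en-1-ol F8.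
   - Bu4NF gives (1S,4R)-1-(prop-2-en-1-yl)cyclopent-2-ene-1,4-diol F9.
   - MnO2 gives (S)-4-hydroxy-4-(prop-2-en-1-yl)cyclopent-2-en-1-one F10.
   - Et3SiOTf and 2,6-lutidine give (S)-4-(prop-2-en-1-yl)-4-[(triethylsilyl)oxy]cyclopent-2-en-1-one F11.
   - Ozonolysis of the electron-rich terminal alkene in preference to the enone (O3, CH2Cl2, −78 °C; then Me2S) gives 2-{(1S)-4-oxo-1-[(triethylsilyl)oxy]cyclopent-2-en-1-yl}acetaldehyde F12.
   - Bromine addition and dehydrobromination (Br2, then Et3N) come back to the route at 9.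

Further compounds
F1 | step 12 | (4R,5Z)-2-bromo-5-(iodomethylidene)-4-[(2Z,5Z)-octa-2,5-dien-1-yl]-4-[(triethylsilyl)oxy]cyclopent-2-en-1-one | CC/C=C\C/C=C\C[C@@]1(O[Si](CC)(CC)CC)C=C(Br)C(=O)/C1=C\I
F2 | step 8 | 2-{(1R,4R)-4-[(tert-butyldimethylsilyl)oxy]-1-[(triethylsilyl)oxy]cyclopent-2-en-1-yl}acetaldehyde | O=CC[C@@]1(O[Si](CC)(CC)CC)C=C[C@H](O[Si](C)(C)C(C)(C)C)C1
F3 | step 8 | (1S,4R)-4-[(tert-butyldimethylsilyl)oxy]-1-[(2Z,5Z)-octa-2,5-dien-1-yl]-1-[(triethylsilyl)oxy]cyclopent-2-ene | CC/C=C\C/C=C\C[C@@]1(O[Si](CC)(CC)CC)C=C[C@H](O[Si](C)(C)C(C)(C)C)C1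
F4 | step 8 | (1S,4R)-1-[(2Z,5Z)-octa-2,5-dien-1-yl]cyclopent-2-ene-1,4-diol | CC/C=C\C/C=C\C[C@@]1(O)C=C[C@H](O)C1
F5 | step 8 | (S)-4-hydroxy-4-[(2Z,5Z)-octa-2,5-dien-1-yl]cyclopent-2-en-1-one | CC/C=C\C/C=C\C[C@@]1(O)C=CC(=O)C1
F6 | step 8 | (4S)-4-hydroxy-4-[(2Z,5Z)-octa-2,5-dien-1-yl]-6-oxabicyclo[3.1.0]hexan-2-one (epoxide diastereomers) | CC/C=C\C/C=C\C[C@@]1(O)C2OC2C(=O)C1
F7 | step 8 | (S)-2-bromo-4-hydroxy-4-[(2Z,5Z)-octa-2,5-dien-1-yl]cyclopent-2-en-1-one | CC/C=C\C/C=C\C[C@@]1(O)C=C(Br)C(=O)C1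
F8 | step 5 | (1S,4R)-4-[(tert-butyldimethylsilyl)oxy]-1-(prop-2-en-1-yl)cyclopent-2-en-1-ol | C=CC[C@@]1(O)C=C[C@H](O[Si](C)(C)C(C)(C)C)C1
F9 | step 5 | (1S,4R)-1-(prop-2-en-1-yl)cyclopent-2-ene-1,4-diol | C=CC[C@@]1(O)C=C[C@H](O)C1
F10 | step 5 | (S)-4-hydroxy-4-(prop-2-en-1-yl)cyclopent-2-en-1-one | C=CC[C@@]1(O)C=CC(=O)C1
F11 | step 5 | (S)-4-(prop-2-en-1-yl)-4-[(triethylsilyl)oxy]cyclopent-2-en-1-one | C=CC[C@@]1(O[Si](CC)(CC)CC)C=CC(=O)C1
F12 | step 5 | 2-{(1S)-4-oxo-1-[(triethylsilyl)oxy]cyclopent-2-en-1-yl}acetaldehyde | O=CC[C@@]1(O[Si](CC)(CC)CC)C=CC(=O)C1
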